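## Structural features

The target is the 3-hydroxy-4-methoxybenzoate of a daucane-type sesquiterpene diol. Its core is a cis-fused bicyclo[5.3.0]decene in which a cyclopentane (C6–C7–C8–C9–C10) and a cycloheptene (C10–C1–C2–C3–C4–C5–C6) share the C6–C10 bond. The locants used throughout are: C1 the ester-bearing CH, C2=C3 the trisubstituted alkene with its methyl on C3, C4 and C5 the CH2 pair of the large ring, C6 the quaternary methyl carbon, C7 and C8 the CH2 pair of the small ring, C9 the tertiary carbinol carbon with the isopropyl group, C10 the ring-fusion CH. The four stereocentres form one cluster around C10 (1R,6R,9R,10S): H10 and the C6 methyl are cis, the isopropyl group lies on their face, and the C9 hydroxyl and the C1 acyloxy group lie on the other face. Fragile points are the secondary allylic ester (it can ionise to an allyl cation that is tertiary at C3, and base cleaves it), the free phenol, the tertiary alcohol 1,3 to the C1 oxygen (dehydration or retro-aldol cleavage as soon as C1 is a ketone), and C10, which can epimerise whenever C9 or C1 is a carbonyl. The real difficulty is the quaternary C6 at the fusion of a seven-membered ring, whose absolute configuration has to be fixed with no functional handle nearby; the other three centres must then be set relative to it. The key step uses the fact that C10 and C6 are the α- and β-carbons of a 3-methylcyclopent-2-enone with its carbonyl at C9, and that a vinyl group C4=C5 can hang from C10 on the three-atom chain C1–C2–C3, the length needed for a 1,5-closure. Because C3 is sp2 only in the target, it can be sp3 and stereogenic for most of the route, carry the absolute configuration into C6, and then be flattened.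

## Logic of the disconnections

**22 to 21, then 16 and 19 (19 from 17).** The two Si–O bonds and the acyl–O bond at C1 are cut first, because the allylic ester and the phenol are the most fragile parts and should appear last. The phenol of 17 must be masked as in 19 so that the acid cannot acylate itself. This reduces the problem to the bicyclic alcohol 16. The forward steps must acylate a hindered secondary allylic alcohol without ionising it, and remove silicon under near-neutral conditions.

**16 to 15.** The C1–H bond is cut (carbonyl reduction). With C1 as a ketone one stereocentre is removed, and the same carbonyl can serve earlier for the unsaturation and, masked, as a spectator during the key step. The forward step must be 1,2-selective and deliver hydride on the face of H10.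

**15 to 14 to 13.** The C2=C3 π bond is removed. With C3 sp3 it can be a stereocentre, and because C6 has no hydrogen, dehydrogenation of the C1 ketone can only go toward C2–C3. The forward step needs enolisation toward C2 and a capped C9 hydroxyl.

**13 to 12 to 11.** The C9–isopropyl bond is cut and C1 is returned to its ketal. C9 is needed as a carbonyl earlier, as chromophore and as electron acceptor. This leaves 11 with three stereocentres, one of them temporary. The forward steps need a nucleophile that enters on the face of H10 and a ketal hydrolysis that spares the tertiary alcohol.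

**11 to 10 to 9.** Backwards, C10–C4 is re-formed to give 10, and then C10–C4 and C5–C6 are cut together. This is the strategic cut: the seven-membered ring, the quaternary C6 and the ring fusion all go back to a monocyclic enone with one stereocentre. The forward step needs face selection by C3, opening of the correct cyclobutane bond, and protonation of C10 to the cis fusion.

**9 to 8.** The C10=C6 double bond is cut (aldol condensation). This gives an acyclic 1,4-diketone. The forward step requires the C10 enolate to close on the methyl ketone and the dioxolane to survive base.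

**8 to 6 and 7.** The C8–C9 bond is cut. The 1,4-dicarbonyl relationship calls for an acyl anion equivalent at C9, which leads to a commodity enone and an aldehyde. The demand is that this anion equivalent be generated next to a β-ketal.

**6 to 5 to 4 to 3.** The oxidation level at C9 is adjusted, the C1 ketal removed, and the C1–C10 bond cut (Claisen condensation with an acetate enolate). This leads to a five-carbon ester holding the only stereocentre. C1 must be ketalised before any carbanion is made at C10.

**3 to 1 and 2.** The C3–C4 bond is cut (conjugate addition of a vinyl group). The one centre that must be bought by asymmetric catalysis is thus set in the first step on the cheapest materials. The catalyst must distinguish the methyl arm from the CH2CO2Et arm.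

## Other disconnections considered

**Alternative 1:** The cut removes C6–C7 and C9–C10 and leads to the symmetric dienone A1 and the cyclopropanol A2. Forward, Et2Zn would open A2 to the zinc homoenolate, a monovalent copper catalyst (for example CuBr·SMe2 with a chiral ligand) would add it to C6 of A1, and the zinc enolate at C10 would close on the isopropyl ketone to give A3.
- In its favour: A3 holds every carbon of the terpene part and is the C9-hydroxy form of 15, so only reduction, acylation and deprotection would remain. The symmetric A1 raises no regiochemical question. An aldol closure through a chelated enolate should put the hydroxyl on the side of the C1 carbonyl, as required.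
- Against it here: conjugate addition to a β,β-disubstituted enone carbon by a weakly nucleophilic, functionalised homoenolate is the hardest kind of conjugate addition. A silyl chloride activator would trap the enolate and split the annulation into two steps. The chiral copper catalyst would have to select between the two enantiotopic faces of each C=C of A1 on this reluctant pair. A3 can revert by retro-aldol cleavage.
- Comparison: in structure the alternative is the equal of the chosen plan, and in step economy it is clearly the better. In mechanism the chosen plan is the safer, because light-driven bond formation at C6 is little affected by steric hindrance.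

**Alternative 2:** The cut removes C1–C10 and O–C9 of the isoxazoline A5 and leads to the (Z)-enal oxime A4, a cyclopentene (C9=C10, isopropyl on C9) with the quaternary C6 carrying the chain. Forward, NaOCl would oxidise the oxime to the conjugated nitrile oxide, which would add across C9=C10 and close the seven-membered ring; N–O cleavage (Mo(CO)6, wet MeCN) and hydrolysis would then give A3.
- In its favour: oxygen and carbon are delivered to one face of the cyclopentene, and the tether from C6 decides which face. C9 and C10 are therefore fixed by geometry, not by a facial preference. On this point the alternative is better than the chosen plan, which relies on convex-face attack in step 8 and on protonation in step 7. No β-hydroxy ketone has to pass through acid.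
- Against it here: C6 must be made as a single enantiomer beforehand in a cyclopentene, a separate problem. The dipolarophile is an unactivated trisubstituted alkene whose more substituted carbon must take the oxygen. The cycloaddition closes a seven-membered ring and has to outrun dimerisation of the nitrile oxide. The (Z)-enal geometry is easily lost.
- Comparison: in stereochemical security at C9 and C10 the alternative is the equal or the better. Its ring-forming step is less certain than the chosen one. The step count should be about equal.

Key step: step 7

Assumption: the target is taken exactly as drawn (cis-fused, H10 and the C6 methyl on one face, O1 and O9 on the other); the sense of induction of the chiral diene in step 1 is not predicted, so the ligand enantiomer is defined by its outcome (3S).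

## Steps

**Step 1**
Reactants: 1 ethyl (E)-but-2-enoate; 2 potassium vinyltrifluoroborate
Product: 3 ethyl (3S)-3-methylpent-4-enoate
Conditions: [RhCl(C2H4)2]2 (2.5 mol%), chiral diene 2,5-diphenylbicyclo[2.2.2]octa-2,5-diene (5.5 mol%, the enantiomer that leads to 3S), KOH (0.2 equiv), dioxane–H2O 10:1, 50 °C
Reagents that add atoms: none
Why: Rhodium-catalysed asymmetric 1,4-addition of an alkenylboron reagent to an enoate: transmetallation gives a monovalent rhodium–vinyl species, insertion of the crotonate sets C3 under control of the chiral diene, and water protonates the rhodium enolate. The ethylene precatalyst is used instead of a 1,5-cyclooctadiene complex, because that achiral diene would compete with the chiral diene for the metal and open a racemic channel.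

**Step 2**
Reactants: 3 ethyl (3S)-3-methylpent-4-enoate
Product: 4 ethyl (5S)-5-methyl-3-oxohept-6-enoate
Conditions: EtOAc (3.5 equiv), LiN(SiMe3)2 (3.6 equiv), THF, –78 °C; then 3, –78 → –30 °C; AcOH
Reagents that add atoms: ethyl acetate, CCOC(C)=O
Why: Crossed Claisen condensation: the lithium enolate of ethyl acetate attacks the ester carbonyl of 3 and the β-keto ester leaves the equilibrium as its enolate, which is why an excess of enolate is used. C3 is β to the carbonyl groups and has no acidic hydrogen, so its configuration is not at risk.

**Step 3**
Reactants: 4 ethyl (5S)-5-methyl-3-oxohept-6-enoate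
Product: 5 ethyl {2-[(2S)-2-methylbut-3-en-1-yl]-1,3-dioxolan-2-yl}acetate
Conditions: HOCH2CH2OH (5 equiv), p-toluenesulfonic acid monohydrate (5 mol%), benzene, reflux with azeotropic removal of water
Reagents that add atoms: ethane-1,2-diol, OCCO
Why: Acid-catalysed ketalisation of the ketone carbonyl, driven by removal of water; the ester carbonyl is not electrophilic enough to react. Ketalising now means that no carbanion is ever made at C10 while C1 is a free ketone.

**Step 4**
Reactants: 5 ethyl {2-[(2S)-2-methylbut-3-en-1-yl]-1,3-dioxolan-2-yl}acetate
Product: 6 {2-[(2S)-2-methylbut-3-en-1-yl]-1,3-dioxolan-2-yl}acetaldehyde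
Conditions: i-Bu2AlH (1.1 equiv), CH2Cl2, –78 °C; MeOH, then aq. potassium sodium tartrate
Reagents that add atoms: none
Why: Partial reduction of an ester: the aluminium hemiacetal formed at –78 °C, held by coordination to a dioxolane oxygen, does not collapse until work-up, so the aldehyde is not reduced further. 6 is used at once, because a β,β-dialkoxy aldehyde can lose alkoxide on standing with base.

**Step 5**
Reactants: 6 {2-[(2S)-2-methylbut-3-en-1-yl]-1,3-dioxolan-2-yl}acetaldehyde; 7 but-3-en-2-one
Product: 8 1-{2-[(2S)-2-methylbut-3-en-1-yl]-1,3-dioxolan-2-yl}hexane-2,5-dione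
Conditions: 7 (1.5 equiv), 3-benzyl-5-(2-hydroxyethyl)-4-methylthiazolium chloride (15 mol%), Et3N (0.5 equiv), EtOH, 70 °C
Reagents that add atoms: none
Why: Stetter reaction: the thiazol-2-ylidene adds to the aldehyde, proton transfer gives the acyl anion equivalent, and this adds 1,4 to 7 and releases the catalyst, forming C8–C9. Aliphatic aldehydes and methyl vinyl ketone are the standard partners of this reaction.

**Step 6**
Reactants: 8 1-{2-[(2S)-2-methylbut-3-en-1-yl]-1,3-dioxolan-2-yl}hexane-2,5-dione
Product: 9 3-methyl-2-{2-[(2S)-2-methylbut-3-en-1-yl]-1,3-dioxolan-2-yl}cyclopent-2-en-1-one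
Conditions: KOH (0.3 M), MeOH–H2O, 50 °C
Reagents that add atoms: none
Why: Intramolecular aldol condensation: the C10 enolate adds to the methyl ketone carbonyl (C6), closes the five-membered ring, and loss of water gives the tetrasubstituted enone, as in the classical conversion of 2,5-diketones into 2-alkyl-3-methylcyclopent-2-enones; the other aldol mode is reversible and leads to the less substituted enone. Opening of the dioxolane by β-elimination from the C10 enolate is reversible, since the alkoxide stays tethered and can re-add, so it should not divert material.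

**Step 7**
Reactants: 9 3-methyl-2-{2-[(2S)-2-methylbut-3-en-1-yl]-1,3-dioxolan-2-yl}cyclopent-2-en-1-one
Product: 11 (3R,6R,10R)-1,1-(ethylenedioxy)-3,6-dimethyl-cis-bicyclo[5.3.0]decan-9-one (text locants; H10 cis to the C6 methyl), via cyclobutane photoadduct 10 (not isolated)
Conditions: hν (medium-pressure Hg lamp, borosilicate filter, λ > 300 nm), degassed CH2Cl2 (0.01 M), –40 °C; evaporate; then SmI2 (2.5 equiv), t-BuOH (2 equiv), THF–DMPU, –78 → 0 °C; aq. NH4Cl
Reagents that add atoms: none
Why: Excitation of the enone and intersystem crossing give the triplet, whose α-carbon C10 bonds to the internal alkene carbon C4; the 1,4-biradical (tertiary C6, primary C5) then closes C5–C6 after spin inversion, so the quaternary C6 is made without any steric demand on a nucleophile. The closest known reaction type is the intramolecular enone–alkene [2+2] photocycloaddition of 2-(pent-4-enyl)cycloalk-2-enones to straight adducts, followed by single-electron cleavage of a cyclobutyl ketone. Ring closures: the five-membered carbocycle C10–C1–C2–C3–C4 forms by 1,5 (5-exo) closure, as the rule of five requires for a three-atom tether; the four-membered ring C10–C4–C5–C6 forms by radical recombination with both fusions necessarily cis; the seven-membered ring is not closed but uncovered when SmI2 transfers an electron to the C9 carbonyl and the ketyl breaks C10–C4. That bond is the one cleaved because it is exocyclic to the cyclopentanone and nearly parallel to the ketyl p orbital, whereas C10–C6 lies close to the carbonyl plane and C10–C1 is unstrained; the C4 radical is reduced and protonated to CH2. C6 is set in the light stage by the enone face that the vinyl group reaches, and C3 controls this: in the envelope of the forming five-membered ring the C3 methyl sits pseudo-equatorial (exo on the bicyclo[3.2.0] unit, cis to H4), away from the cyclobutane carbons and from an axial dioxolane oxygen on C1, and with (S)-C3 this places the C6 methyl as in the target (descriptor 6S in 10 and 6R in 11, a change of ligand ranking only). C10 is set last, when the trivalent samarium enolate is protonated on the face of the C6 methyl (the other face is covered by C5 and the large ring), which gives the cis fusion that is also expected to be the more stable at this epimerisable centre. The selectivities needed are straight over crossed addition (secured by the tether length), intra- over intermolecular reaction (high dilution), the facial preference just described (helped by low temperature and by the gem-dialkoxy C1, which folds the tether), and ring opening before further reduction (the product stays as its enolate until work-up).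

**Step 8**
Reactants: 11 (3R,6R,10R)-1,1-(ethylenedioxy)-3,6-dimethyl-cis-bicyclo[5.3.0]decan-9-one
Product: 12 (3R,6R,9R,10R)-1,1-(ethylenedioxy)-3,6-dimethyl-9-(propan-2-yl)-cis-bicyclo[5.3.0]decan-9-ol (text locants)
Conditions: i-PrMgCl (3 equiv), CeCl3 (3 equiv, dried), THF, –78 → 0 °C; aq. NH4Cl
Reagents that add atoms: isopropylmagnesium chloride, CC(C)[Mg]Cl
Why: 1,2-Addition of an organocerium reagent, which is much less basic than the Grignard reagent and so suppresses enolisation of C10–H and β-hydride reduction at this hindered ketone. The nucleophile should enter on the convex face, the face of H10 and the C6 methyl, because the other face of C9 is covered by the dioxolane-bearing C1 and the large ring; this puts the isopropyl group cis to H10 and the hydroxyl on the side of C1 (9R).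

**Step 9**
Reactants: 12 (3R,6R,9R,10R)-1,1-(ethylenedioxy)-3,6-dimethyl-9-(propan-2-yl)-cis-bicyclo[5.3.0]decan-9-ol
Product: 13 (3R,6R,9R,10R)-9-hydroxy-3,6-dimethyl-9-(propan-2-yl)-cis-bicyclo[5.3.0]decan-1-one (text locants)
Conditions: pyridinium p-toluenesulfonate (0.2 equiv), acetone–H2O 10:1, 50 °C
Reagents that add atoms: water, O
Why: Acid-catalysed hydrolysis of the dioxolane through the oxocarbenium ion at C1; the weak acid is chosen so that the tertiary alcohol, now β to a ketone, is neither ionised nor eliminated. C10 is flanked by two fully substituted carbons, so enolisation toward it (the path to epimerisation, dehydration or retro-aldol cleavage) should be slow.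

**Step 10**
Reactants: 13 (3R,6R,9R,10R)-9-hydroxy-3,6-dimethyl-9-(propan-2-yl)-cis-bicyclo[5.3.0]decan-1-one
Product: 14 (3R,6R,9R,10S)-3,6-dimethyl-9-(propan-2-yl)-1,9-bis(trimethylsilyloxy)-cis-bicyclo[5.3.0]dec-1-ene (text locants; enol ether C1=C2)
Conditions: Me3SiOTf (2.5 equiv), Et3N (4 equiv), CH2Cl2, –78 → 0 °C
Reagents that add atoms: trimethylsilyl trifluoromethanesulfonate, C[Si](C)(C)OS(=O)(=O)C(F)(F)F
Why: Silylation of the hydroxyl and soft enolisation of the silyl-activated carbonyl: Et3N should take a proton from the open C2 methylene and not from C10–H, which is shielded by C6 and C9 and would give a strained tetrasubstituted enol ether. Capping O9 also shuts off retro-aldol cleavage in the following steps.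

**Step 11**
Reactants: 14 (3R,6R,9R,10S)-3,6-dimethyl-9-(propan-2-yl)-1,9-bis(trimethylsilyloxy)-cis-bicyclo[5.3.0]dec-1-ene
Product: 15 (6R,9R,10R)-3,6-dimethyl-9-(propan-2-yl)-9-(trimethylsilyloxy)-cis-bicyclo[5.3.0]dec-2-en-1-one (text locants)
Conditions: Pd(OAc)2 (1.1 equiv), MeCN, 25 °C
Reagents that add atoms: none
Why: Ito–Saegusa oxidation: the silyl enol ether gives a divalent palladium enolate bound at C2, and syn β-hydride elimination of H3 releases the C2=C3 enone and zerovalent palladium. H3 is the only β-hydrogen available, so the double bond can only appear at C2=C3; the temporary stereocentre C3 is erased here.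

**Step 12**
Reactants: 15 (6R,9R,10R)-3,6-dimethyl-9-(propan-2-yl)-9-(trimethylsilyloxy)-cis-bicyclo[5.3.0]dec-2-en-1-one
Product: 16 (1R,6R,9R,10S)-3,6-dimethyl-9-(propan-2-yl)-9-(trimethylsilyloxy)-cis-bicyclo[5.3.0]dec-2-en-1-ol (text locants)
Conditions: NaBH4 (1.5 equiv), CeCl3·7H2O (1.2 equiv), MeOH, –78 → –40 °C; aq. NH4Cl at –40 °C
Reagents that add atoms: none
Why: Luche reduction: the cerium salt makes the borohydride a hard donor and activates the carbonyl, so only 1,2-addition should occur. Hydride should come from the face of H10 and the C6 methyl, because the other face of C1 is blocked by C9 and its Me3SiO group; the new hydroxyl is then trans to H10 and on the side of O9 (1R).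

**Step 13**
Reactants: 17 3-hydroxy-4-methoxybenzoic acid
Product: 19 3-[(tert-butyldimethylsilyl)oxy]-4-methoxybenzoic acid, via silyl ester 18 (not isolated)
Conditions: t-BuMe2SiCl (2.3 equiv), imidazole (4.5 equiv), DMF, 25 °C; then AcOH–THF–H2O 3:1:1, 25 °C
Reagents that add atoms: tert-butyldimethylsilyl chloride, CC(C)(C)[Si](C)(C)Cl
Why: Imidazole-promoted silylation of both the phenol and the acid; the silyl ester is far more labile than the aryl silyl ether and is hydrolysed selectively by aqueous acetic acid. The masked phenol cannot act as a nucleophile in the acylation.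

**Step 14**
Reactants: 16 (1R,6R,9R,10S)-3,6-dimethyl-9-(propan-2-yl)-9-(trimethylsilyloxy)-cis-bicyclo[5.3.0]dec-2-en-1-ol; 19 3-[(tert-butyldimethylsilyl)oxy]-4-methoxybenzoic acid
Product: 21 (1R,6R,9R,10S)-3,6-dimethyl-9-(propan-2-yl)-9-(trimethylsilyloxy)-cis-bicyclo[5.3.0]dec-2-en-1-yl 3-[(tert-butyldimethylsilyl)oxy]-4-methoxybenzoate (text locants), via acid chloride 20 (not isolated)
Conditions: 19, (COCl)2 (1.2 equiv), N,N-dimethylformamide (cat.), CH2Cl2, 0 → 25 °C, evaporate; then 16, Et3N (3 equiv), 4-(dimethylamino)pyridine (0.3 equiv), CH2Cl2, 0 → 25 °C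
Reagents that add atoms: none
Why: Acid chloride formation followed by O-acylation under nucleophilic catalysis (acylpyridinium intermediate), the most forcing standard method for a hindered secondary alcohol; the silylated tertiary O9 is inert. The C1–O bond is not touched, so C1 keeps its configuration, and the basic medium avoids ionisation of the allylic system.

**Step 15**
Reactants: 21 (1R,6R,9R,10S)-3,6-dimethyl-9-(propan-2-yl)-9-(trimethylsilyloxy)-cis-bicyclo[5.3.0]dec-2-en-1-yl 3-[(tert-butyldimethylsilyl)oxy]-4-methoxybenzoate
Product: 22 (3R,3aS,4R,8aR)-3-hydroxy-6,8a-dimethyl-3-(propan-2-yl)-1,2,3,3a,4,7,8,8a-octahydroazulen-4-yl 3-hydroxy-4-methoxybenzoate (the target; 1R,6R,9R,10S in text locants)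
Conditions: Bu4NF (2.5 equiv), AcOH (2.5 equiv), THF, 0 → 25 °C
Reagents that add atoms: none
Why: Fluoride cleaves the aryl silyl ether and the tertiary trimethylsilyl ether through pentacoordinate silicon. Acetic acid buffers the phenoxide and alkoxide so that the allylic benzoate is neither cleaved nor shifted.

## Compound list

1 | ethyl (E)-but-2-enoate | CCOC(=O)/C=C/C | starting material
2 | potassium vinyltrifluoroborate | [K+].C=C[B-](F)(F)F | starting material
3 | ethyl (3S)-3-methylpent-4-enoate | C=C[C@@H](C)CC(=O)OCC | intermediate
4 | ethyl (5S)-5-methyl-3-oxohept-6-enoate | C=C[C@@H](C)CC(=O)CC(=O)OCC | intermediate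
5 | ethyl {2-[(2S)-2-methylbut-3-en-1-yl]-1,3-dioxolan-2-yl}acetate | C=C[C@@H](C)CC1(OCCO1)CC(=O)OCC | intermediate
6 | {2-[(2S)-2-methylbut-3-en-1-yl]-1,3-dioxolan-2-yl}acetaldehyde | C=C[C@@H](C)CC1(OCCO1)CC=O | intermediate
7 | but-3-en-2-one | CC(=O)C=C | starting material
8 | 1-{2-[(2S)-2-methylbut-3-en-1-yl]-1,3-dioxolan-2-yl}hexane-2,5-dione | C=C[C@@H](C)CC1(OCCO1)CC(=O)CCC(C)=O | intermediate
9 | 3-methyl-2-{2-[(2S)-2-methylbut-3-en-1-yl]-1,3-dioxolan-2-yl}cyclopent-2-en-1-one | C=C[C@@H](C)CC1(OCCO1)C2=C(C)CCC2=O | intermediate
10 | cyclobutane photoadduct (3S,4R,6S,10S in text locants): cyclopentanone C6–C7–C8–C9(=O)–C10, cyclobutane C10–C4–C5–C6, cyclopentane C10–C1–C2–C3–C4, dioxolane spiro at C1, methyls on C3 (cis to H4) and C6 | O=C1CC[C@@]2(C)C[C@@H]3[C@@H](C)CC4(OCCO4)[C@]123 | intermediate (not isolated)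
11 | (3R,6R,10R)-1,1-(ethylenedioxy)-3,6-dimethyl-cis-bicyclo[5.3.0]decan-9-one (text locants) | O=C1CC[C@@]2(C)CC[C@@H](C)CC3(OCCO3)[C@@H]12 | intermediate
12 | (3R,6R,9R,10R)-1,1-(ethylenedioxy)-3,6-dimethyl-9-(propan-2-yl)-cis-bicyclo[5.3.0]decan-9-ol (text locants) | CC(C)[C@]1(O)CC[C@@]2(C)CC[C@@H](C)CC3(OCCO3)[C@@H]12 | intermediate
13 | (3R,6R,9R,10R)-9-hydroxy-3,6-dimethyl-9-(propan-2-yl)-cis-bicyclo[5.3.0]decan-1-one (text locants) | CC(C)[C@]1(O)CC[C@@]2(C)CC[C@@H](C)CC(=O)[C@@H]12 | intermediate
14 | (3R,6R,9R,10S)-3,6-dimethyl-9-(propan-2-yl)-1,9-bis(trimethylsilyloxy)-cis-bicyclo[5.3.0]dec-1-ene (text locants) | CC(C)[C@]1(O[Si](C)(C)C)CC[C@@]2(C)CC[C@@H](C)C=C(O[Si](C)(C)C)[C@@H]12 | intermediate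
15 | (6R,9R,10R)-3,6-dimethyl-9-(propan-2-yl)-9-(trimethylsilyloxy)-cis-bicyclo[5.3.0]dec-2-en-1-one (text locants) | CC(C)[C@]1(O[Si](C)(C)C)CC[C@@]2(C)CCC(C)=CC(=O)[C@@H]12 | intermediate
16 | (1R,6R,9R,10S)-3,6-dimethyl-9-(propan-2-yl)-9-(trimethylsilyloxy)-cis-bicyclo[5.3.0]dec-2-en-1-ol (text locants) | CC(C)[C@]1(O[Si](C)(C)C)CC[C@@]2(C)CCC(C)=C[C@@H](O)[C@@H]12 | intermediate
17 | 3-hydroxy-4-methoxybenzoic acid | COc1ccc(C(=O)O)cc1O | starting material
18 | tert-butyldimethylsilyl 3-[(tert-butyldimethylsilyl)oxy]-4-methoxybenzoate | COc1ccc(C(=O)O[Si](C)(C)C(C)(C)C)cc1O[Si](C)(C)C(C)(C)C | intermediate (not isolated)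
19 | 3-[(tert-butyldimethylsilyl)oxy]-4-methoxybenzoic acid | COc1ccc(C(=O)O)cc1O[Si](C)(C)C(C)(C)C | intermediate
20 | 3-[(tert-butyldimethylsilyl)oxy]-4-methoxybenzoyl chloride | COc1ccc(C(=O)Cl)cc1O[Si](C)(C)C(C)(C)C | intermediate (not isolated)
21 | (1R,6R,9R,10S)-3,6-dimethyl-9-(propan-2-yl)-9-(trimethylsilyloxy)-cis-bicyclo[5.3.0]dec-2-en-1-yl 3-[(tert-butyldimethylsilyl)oxy]-4-methoxybenzoate (text locants) | COc1ccc(C(=O)O[C@@H]2C=C(C)CC[C@]3(C)CC[C@@](O[Si](C)(C)C)(C(C)C)[C@H]23)cc1O[Si](C)(C)C(C)(C)C | intermediate
22 | (3R,3aS,4R,8aR)-3-hydroxy-6,8a-dimethyl-3-(propan-2-yl)-1,2,3,3a,4,7,8,8a-octahydroazulen-4-yl 3-hydroxy-4-methoxybenzoate | COc1ccc(C(=O)O[C@@H]2C=C(C)CC[C@]3(C)CC[C@@](O)(C(C)C)[C@H]23)cc1O | target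

## Step count and least certain steps

Total step count: 15. Longest linear sequence: 14 steps (steps 1–12, 14 and 15, from 1); step 13 is a one-step branch.

**Step 7 (key step).**
- In the light stage, hydrogen transfer inside the 1,4-biradical and incomplete discrimination of the two enone faces by a single methyl group would lower the yield.
- The more likely failure is in the electron-transfer stage. The trivalent samarium enolate is strongly Lewis acidic and carries the dioxolane on the carbon next to it, so it may expel a ketal oxygen by β-elimination, or the ketone may be reduced further before work-up.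
- Fallback: it sets out from 10, isolated by chromatography after irradiation (which also removes a minor photoadduct), and returns to 11. Lithium in liquid ammonia–THF at –78 °C cleaves the same bond and leaves a lithium enolate. After removal of ammonia this is trapped with Me3SiCl–Et3N as the trimethylsilyl enol ether (3R,6R)-1,1-(ethylenedioxy)-3,6-dimethyl-9-(trimethylsilyloxy)bicyclo[5.3.0]dec-9-ene F1. Buffered protodesilylation (Bu4NF–AcOH, THF, –78 °C) then puts the proton on C10 in a separate, controllable operation and gives 11.

**Step 1.**
- Insertion of the small, weakly electrophilic crotonate may be slow, so that protodeboronation and oligomerisation of the vinylboron reagent compete. Face discrimination between the methyl and CH2CO2Et arms may be incomplete.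
- Fallback: it sets out from 1 and returns to 3. Reduction of 1 with i-Bu2AlH gives (E)-but-2-en-1-ol F2 (also an article of commerce). Methyl chloroformate and pyridine give (E)-but-2-en-1-yl methyl carbonate F3. Branched-selective asymmetric allylic alkylation of diethyl malonate ([Ir(cod)Cl]2 with a chiral phosphoramidite) gives diethyl 2-[(2R)-but-3-en-2-yl]propanedioate F4. Krapcho dealkoxycarbonylation (NaCl, wet DMSO, 150 °C) gives 3.

**Step 5.**
- Under the amine–thiazolium conditions the aldehyde may enolise at C10 and lose a dioxolane oxygen by β-elimination, or condense with itself.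
- Fallback: it sets out from 5 and returns to 8, with the carbanion placed at C9, where no leaving group is adjacent. LiAlH4 reduces 5 to 2-{2-[(2S)-2-methylbut-3-en-1-yl]-1,3-dioxolan-2-yl}ethan-1-ol F5. Iodine, PPh3 and imidazole give 2-(2-iodoethyl)-2-[(2S)-2-methylbut-3-en-1-yl]-1,3-dioxolane F6. NaNO2 in DMF gives 2-[(2S)-2-methylbut-3-en-1-yl]-2-(2-nitroethyl)-1,3-dioxolane F7. Conjugate addition of its nitronate to 7 (catalytic 1,8-diazabicyclo[5.4.0]undec-7-ene) gives 6-{2-[(2S)-2-methylbut-3-en-1-yl]-1,3-dioxolan-2-yl}-5-nitrohexan-2-one F8. A reductive Nef reaction (NaOMe, then TiCl3 buffered with NH4OAc) gives 8.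

**Step 8.**
- The secondary, β-hydrogen-bearing nucleophile may enolise or reduce the hindered ketone instead of adding, and the angular methyl on the convex face may erode the facial preference.
- Fallback: it sets out from 11 and returns to 12. Isopropenylmagnesium bromide with CeCl3, a smaller sp2 nucleophile with no hydride to transfer, gives (3R,6R,9S,10R)-1,1-(ethylenedioxy)-3,6-dimethyl-9-(prop-1-en-2-yl)-cis-bicyclo[5.3.0]decan-9-ol F9. Hydrogenation of its only alkene (H2, PtO2, EtOAc) gives 12.

**Step 9.**
- The hindered dioxolane may hydrolyse slowly, and stronger acid would invite dehydration of the tertiary alcohol across C9–C10 or retro-aldol opening once C1 is a ketone.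
- Fallback: it sets out from 12 and returns to 14, with the hydroxyl capped before the ketone is unveiled. N-(Trimethylsilyl)imidazole gives (3R,6R,9R,10R)-1,1-(ethylenedioxy)-3,6-dimethyl-9-(propan-2-yl)-9-(trimethylsilyloxy)-cis-bicyclo[5.3.0]decane F10. Neutral transketalisation (catalytic iodine in dry acetone) gives (3R,6R,9R,10R)-3,6-dimethyl-9-(propan-2-yl)-9-(trimethylsilyloxy)-cis-bicyclo[5.3.0]decan-1-one F11. Kinetic enol silylation (LiN(i-Pr)2, Me3SiCl, THF, –78 °C) gives 14.

**Step 12.**
- Hydride may be delivered to the other face of C1, because the seven-membered enone is flexible and its facial bias rests on one neighbouring substituent.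
- Fallback: it sets out from 15 and returns to 21. If the epimer (1S,6R,9R,10S)-3,6-dimethyl-9-(propan-2-yl)-9-(trimethylsilyloxy)-cis-bicyclo[5.3.0]dec-2-en-1-ol F12 is the main product, it is esterified with 19 under Mitsunobu conditions (PPh3, diisopropyl azodicarboxylate, toluene, 0 °C), which inverts C1 and gives 21 directly.

## Further compounds

F1 | step 7 | (3R,6R)-1,1-(ethylenedioxy)-3,6-dimethyl-9-(trimethylsilyloxy)bicyclo[5.3.0]dec-9-ene (text locants; enol ether C9=C10) | C[Si](C)(C)OC1=C2C3(OCCO3)C[C@H](C)CC[C@]2(C)CC1
F2 | step 1 | (E)-but-2-en-1-ol | C/C=C/CO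
F3 | step 1 | (E)-but-2-en-1-yl methyl carbonate | C/C=C/COC(=O)OC
F4 | step 1 | diethyl 2-[(2R)-but-3-en-2-yl]propanedioate | C=C[C@@H](C)C(C(=O)OCC)C(=O)OCC
F5 | step 5 | 2-{2-[(2S)-2-methylbut-3-en-1-yl]-1,3-dioxolan-2-yl}ethan-1-ol | C=C[C@@H](C)CC1(OCCO1)CCO
F6 | step 5 | 2-(2-iodoethyl)-2-[(2S)-2-methylbut-3-en-1-yl]-1,3-dioxolane | C=C[C@@H](C)CC1(OCCO1)CCI
F7 | step 5 | 2-[(2S)-2-methylbut-3-en-1-yl]-2-(2-nitroethyl)-1,3-dioxolane | C=C[C@@H](C)CC1(OCCO1)CC[N+](=O)[O-]
F8 | step 5 | 6-{2-[(2S)-2-methylbut-3-en-1-yl]-1,3-dioxolan-2-yl}-5-nitrohexan-2-one (both epimers at the nitro carbon) | C=C[C@@H](C)CC1(OCCO1)CC(CCC(C)=O)[N+](=O)[O-]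
F9 | step 8 | (3R,6R,9S,10R)-1,1-(ethylenedioxy)-3,6-dimethyl-9-(prop-1-en-2-yl)-cis-bicyclo[5.3.0]decan-9-ol (text locants) | CC(=C)[C@]1(O)CC[C@@]2(C)CC[C@@H](C)CC3(OCCO3)[C@@H]12
F10 | step 9 | (3R,6R,9R,10R)-1,1-(ethylenedioxy)-3,6-dimethyl-9-(propan-2-yl)-9-(trimethylsilyloxy)-cis-bicyclo[5.3.0]decane (text locants) | CC(C)[C@]1(O[Si](C)(C)C)CC[C@@]2(C)CC[C@@H](C)CC3(OCCO3)[C@@H]12
F11 | step 9 | (3R,6R,9R,10R)-3,6-dimethyl-9-(propan-2-yl)-9-(trimethylsilyloxy)-cis-bicyclo[5.3.0]decan-1-one (text locants) | CC(C)[C@]1(O[Si](C)(C)C)CC[C@@]2(C)CC[C@@H](C)CC(=O)[C@@H]12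
F12 | step 12 | (1S,6R,9R,10S)-3,6-dimethyl-9-(propan-2-yl)-9-(trimethylsilyloxy)-cis-bicyclo[5.3.0]dec-2-en-1-ol (text locants) | CC(C)[C@]1(O[Si](C)(C)C)CC[C@@]2(C)CCC(C)=C[C@H](O)[C@@H]12
A1 | alternative 1 | 3,6-dimethylcyclohepta-2,6-dien-1-one | O=C1C=C(C)CCC(C)=C1
A2 | alternative 1 | 1-(propan-2-yl)cyclopropan-1-ol | CC(C)C1(O)CC1
A3 | alternative 1 | (6R,9R,10R)-9-hydroxy-3,6-dimethyl-9-(propan-2-yl)-cis-bicyclo[5.3.0]dec-2-en-1-one (text locants) | O=C1C=C(C)CC[C@]2(C)CC[C@@](O)(C(C)C)[C@H]12
A4 | alternative 2 | (2Z)-3-methyl-5-[1-methyl-3-(propan-2-yl)cyclopent-2-en-1-yl]pent-2-enal (E)-oxime (quaternary centre as drawn) | CC(C)C1=C[C@](C)(CC/C(C)=C\C=N\O)CC1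
A5 | alternative 2 | tricyclic isoxazoline: 4,5-dihydroisoxazole fused across C9–C10 of the cis-bicyclo[5.3.0]dec-2-ene, oxygen on C9, imine carbon C1 | N1=C2C=C(C)CC[C@]3(C)CC[C@@](O1)(C(C)C)[C@H]23
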